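**Retrosynthetic overview**

1. Gnetumontanin B ⇐ its nona-silyl ether ⇐ (Heck reaction; the stilbene ring is attached, not closed) the 6-bromide of the two-ring core (TBS = tert-butyldimethylsilyl, TIPS = triisopropylsilyl).
2. The upper dihydrofuran ring (O1–C2–C3–C3a–C7a) is cut at C2–C3 and C2–O1 in one [4+1] annulation: O1–C7a–C3a–C3 of ring A serve as an o-quinone methide, and C2 is the ylide carbon of a chiral sulfonium salt carried on C7' of the finished lower dihydrobenzofuran.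
3. Enabling feature: O1 is a phenol oxygen of ring A ortho to the doubly benzylic C3, so O1=C7a–C3a=C3 can be unmasked as a quinone methide. C2 is a benzylic CH on an aryl ring with ortho and para oxygens, so it can be an ylide carbon and then give up the sulfide to O1. The oxygen on C4 is silylated, so only O1 can close.
4. The lower dihydrofuran ring is made earlier by the same annulation; its C7'–Br is then turned into CH2OH and the sulfonium salt.
5. Ring order: lower dihydrofuran ring (step 10), then upper dihydrofuran ring (step 18); all benzene rings are bought. One enantiomer of isothiocineole sets all four stereocentres, and silyl ethers allow an acid-free end.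

Key step: step 18

Remark: the (1R,4R,5R) sulfide is assumed to give the (2S,3S) rings; if a model annulation shows the opposite sense, its enantiomer is used in steps 4 and 13 and nothing else changes.

**Route**

Step 1
Reactants: 1 5-bromoresorcinol
Product: 2 1-bromo-3,5-bis(TBS-oxy)benzene
Conditions: TBSCl (2.3 equiv), imidazole, DMF, rt
Reagents that add atoms: tert-butyldimethylsilyl chloride, CC(C)(C)[Si](C)(C)Cl
Why: Silyl ether formation on two unhindered phenols.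

Step 2
Reactants: 3 2,4-dihydroxybenzaldehyde
Product: 4 2,4-bis(TIPS-oxy)benzaldehyde
Conditions: TIPSOTf (2.3 equiv), 2,6-lutidine, CH2Cl2, 0 °C to rt
Reagents that add atoms: triisopropylsilyl triflate, CC(C)[Si](C(C)C)(C(C)C)OS(=O)(=O)C(F)(F)F
Why: The silyl triflate also silylates the hydrogen-bonded ortho hydroxyl, and the bulky triisopropylsilyl group is chosen so that the ortho silyl group should not migrate to the later ylide carbon.

Step 3
Reactants: 4 2,4-bis(TIPS-oxy)benzaldehyde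
Product: 5 [2,4-bis(TIPS-oxy)phenyl]methanol
Conditions: i-Bu2AlH, CH2Cl2, −78 °C; aqueous potassium sodium tartrate
Reagents that add atoms: none
Why: Aldehyde reduction under non-basic conditions, which avoids silyl migration from the ortho phenol oxygen to the new alkoxide.

Step 4
Reactants: 5 [2,4-bis(TIPS-oxy)phenyl]methanol; 6 (1R,4R,5R)-isothiocineole
Product: 8 (1R,4R,5R)-6-[2,4-bis(TIPS-oxy)benzyl]-4,7,7-trimethyl-6-thiabicyclo[3.2.1]octan-6-ium triflate (benzyl group exo on sulfur), via benzylic triflate 7 (not isolated)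
Conditions: Tf2O (1.1 equiv), 2,6-lutidine, CH2Cl2, −78 °C; then 6, −78 to −20 °C
Reagents that add atoms: triflic anhydride, O=S(=O)(OS(=O)(=O)C(F)(F)F)C(F)(F)F
Why: Sulfonium salt formation by S-alkylation of the sulfide with the benzylic triflate 7 made in the flask, fast for this electron-rich benzyl group and expected on the exposed exo lone pair of sulfur.

Step 5
Reactants: 9 2,6-dihydroxybenzaldehyde
Product: 10 3-bromo-2,6-dihydroxybenzaldehyde
Conditions: NBS (1.0 equiv), MeCN, 0 °C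
Reagents that add atoms: N-bromosuccinimide, O=C1CCC(=O)N1Br
Why: Electrophilic aromatic bromination; the two activated positions are equivalent by symmetry, so only one monobromide can form.

Step 6
Reactants: 10 3-bromo-2,6-dihydroxybenzaldehyde
Product: 11 3-bromo-2-hydroxy-6-(TBS-oxy)benzaldehyde
Conditions: TBSCl (1.05 equiv), imidazole, CH2Cl2–DMF, −20 to 0 °C
Reagents that add atoms: tert-butyldimethylsilyl chloride, CC(C)(C)[Si](C)(C)Cl
Why: Sterically controlled silyl ether formation, since the hydroxyl flanked by bromine and formyl should react much more slowly with the bulky chloride than the one flanked by formyl and hydrogen.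

Step 7
Reactants: 2 1-bromo-3,5-bis(TBS-oxy)benzene
Product: 12 3,5-bis(TBS-oxy)phenylmagnesium bromide (titrated THF stock solution, kept under argon)
Conditions: Mg turnings (pre-activated by dry stirring), THF, rt to 45 °C
Reagents that add atoms: magnesium, [Mg]
Why: Grignard reagent formation by insertion of magnesium into the aryl C–Br bond, to which the aryl silyl ethers are inert; one stock solution serves steps 8 and 16.

Step 8
Reactants: 11 3-bromo-2-hydroxy-6-(TBS-oxy)benzaldehyde; 12 3,5-bis(TBS-oxy)phenylmagnesium bromide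
Product: 13 racemic [3-bromo-2-hydroxy-6-(TBS-oxy)phenyl][3,5-bis(TBS-oxy)phenyl]methanol
Conditions: 12 (2.3 equiv, THF solution), THF, −78 to −20 °C; H2O
Reagents that add atoms: none
Why: Grignard addition to the aldehyde after the first equivalent of 12 has deprotonated the phenol, kept cold so that no silyl group shifts to the new alkoxide; the carbinol centre is racemic and is erased in step 10.

Step 9
Reactants: 13 racemic [3-bromo-2-hydroxy-6-(TBS-oxy)phenyl][3,5-bis(TBS-oxy)phenyl]methanol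
Product: 14 racemic 6-bromo-2-{[3,5-bis(TBS-oxy)phenyl](p-tolylsulfonyl)methyl}-3-(TBS-oxy)phenol
Conditions: p-TolSO2H (1.5 equiv), MgSO4, CH2Cl2, rt
Reagents that add atoms: p-toluenesulfinic acid, Cc1ccc(S(=O)O)cc1
Why: Acid-promoted ionisation of the o-hydroxybenzhydrol and S-alkylation of the sulfinate should give the stable sulfone, a base-triggered precursor of the o-quinone methide.

Step 10
Reactants: 14 racemic 6-bromo-2-{[3,5-bis(TBS-oxy)phenyl](p-tolylsulfonyl)methyl}-3-(TBS-oxy)phenol; 8 sulfonium triflate of step 4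
Product: 18 (2S,3S)-7-bromo-4-(TBS-oxy)-3-[3,5-bis(TBS-oxy)phenyl]-2-[2,4-bis(TIPS-oxy)phenyl]-2,3-dihydrobenzofuran (trans), via sulfonium ylide 15 (not isolated), via o-quinone methide 16 (not isolated), via phenoxide sulfonium zwitterion 17 (not isolated)
Conditions: KN(SiMe3)2 (2.05 equiv), THF, −78 to 0 °C
Reagents that add atoms: none
Why: Proposed new method: the [4+1] annulation of step 18 on a simpler pair, in which ylide 15 adds through carbon to the methide carbon of 16 and the phenoxide of zwitterion 17 closes 5-exo-tet with loss of the sulfide, the chiral sulfide fixing C3' in the C–C bond formation and C2' following trans; the closest known reaction types are the trans-selective [4+1] annulations of o-quinone methides with carbonyl-stabilised sulfur ylides and the asymmetric epoxidation with isothiocineole-derived benzylsulfonium ylides.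

Step 11
Reactants: 18 (2S,3S)-7-bromo dihydrobenzofuran of step 10
Product: 20 (2S,3S)-4-(TBS-oxy)-3-[3,5-bis(TBS-oxy)phenyl]-2-[2,4-bis(TIPS-oxy)phenyl]-2,3-dihydrobenzofuran-7-carbaldehyde, via aryllithium 19 (not isolated)
Conditions: t-BuLi (2.1 equiv), THF, −78 °C; DMF; H2O
Reagents that add atoms: N,N-dimethylformamide, CN(C)C=O
Why: Bromine–lithium exchange is faster than any deprotonation at −78 °C, and the aryllithium is formylated by DMF.

Step 12
Reactants: 20 aldehyde of step 11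
Product: 21 [(2S,3S)-4-(TBS-oxy)-3-[3,5-bis(TBS-oxy)phenyl]-2-[2,4-bis(TIPS-oxy)phenyl]-2,3-dihydrobenzofuran-7-yl]methanol
Conditions: i-Bu2AlH, CH2Cl2, −78 °C; aqueous potassium sodium tartrate
Reagents that add atoms: none
Why: Hydride reduction of the aryl aldehyde under non-basic conditions; no stereocentre is touched.

Step 13
Reactants: 21 alcohol of step 12; 6 (1R,4R,5R)-isothiocineole
Product: 23 (1R,4R,5R)-6-{[(2S,3S)-4-(TBS-oxy)-3-[3,5-bis(TBS-oxy)phenyl]-2-[2,4-bis(TIPS-oxy)phenyl]-2,3-dihydrobenzofuran-7-yl]methyl}-4,7,7-trimethyl-6-thiabicyclo[3.2.1]octan-6-ium triflate (exo on sulfur), via benzylic triflate 22 (not isolated)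
Conditions: Tf2O (1.1 equiv), 2,6-lutidine, CH2Cl2, −78 °C; then 6, −78 to −20 °C
Reagents that add atoms: triflic anhydride, O=S(=O)(OS(=O)(=O)C(F)(F)F)C(F)(F)F
Why: Sulfonium salt formation as in step 4; the benzylic carbon carries ortho and para oxygens, so triflate 22 is captured by the sulfide at low temperature before it can alkylate an arene.

Step 14
Reactants: 24 4-bromo-2,6-dimethoxybenzaldehyde
Product: 25 4-bromo-2,6-dihydroxybenzaldehyde
Conditions: BBr3 (3 equiv), CH2Cl2, −78 °C to rt; H2O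
Reagents that add atoms: none
Why: Lewis acid cleavage of two aryl methyl ethers, both ortho to the formyl group.

Step 15
Reactants: 25 4-bromo-2,6-dihydroxybenzaldehyde
Product: 26 4-bromo-2-hydroxy-6-(TBS-oxy)benzaldehyde
Conditions: TBSCl (1.05 equiv), imidazole, CH2Cl2–DMF, −20 to 0 °C
Reagents that add atoms: tert-butyldimethylsilyl chloride, CC(C)(C)[Si](C)(C)Cl
Why: Monosilylation of a symmetric diol; the remaining hydroxyl is hydrogen-bonded to the aldehyde and shielded, so the reaction should stop after one silyl group.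

Step 16
Reactants: 26 4-bromo-2-hydroxy-6-(TBS-oxy)benzaldehyde; 12 3,5-bis(TBS-oxy)phenylmagnesium bromide
Product: 27 racemic [4-bromo-2-hydroxy-6-(TBS-oxy)phenyl][3,5-bis(TBS-oxy)phenyl]methanol
Conditions: 12 (2.3 equiv, THF solution), THF, −78 to −20 °C; H2O
Reagents that add atoms: none
Why: Grignard addition as in step 8; the racemic carbinol centre is erased in step 18.

Step 17
Reactants: 27 carbinol of step 16
Product: 28 racemic 5-bromo-2-{[3,5-bis(TBS-oxy)phenyl](p-tolylsulfonyl)methyl}-3-(TBS-oxy)phenol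
Conditions: p-TolSO2H (1.5 equiv), MgSO4, CH2Cl2, rt
Reagents that add atoms: p-toluenesulfinic acid, Cc1ccc(S(=O)O)cc1
Why: Sulfone formation through the oxygen-stabilised benzhydryl cation, as in step 9.

Step 18
Reactants: 28 sulfone of step 17; 23 sulfonium triflate of step 13
Product: 32 (2S,3S)-6-bromo-4-(TBS-oxy)-3-[3,5-bis(TBS-oxy)phenyl]-2-[(2S,3S)-4-(TBS-oxy)-3-[3,5-bis(TBS-oxy)phenyl]-2-[2,4-bis(TIPS-oxy)phenyl]-2,3-dihydrobenzofuran-7-yl]-2,3-dihydrobenzofuran (both rings trans), via sulfonium ylide 29 (not isolated), via o-quinone methide 30 (not isolated), via phenoxide sulfonium zwitterion 31 (not isolated)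
Conditions: KN(SiMe3)2 (2.05 equiv), THF, −78 to 0 °C (23 deprotonated first at −78 °C, then the potassium phenoxide of 28 added)
Reagents that add atoms: none
Why: Proposed new method: KN(SiMe3)2 turns 23 into ylide 29 and 28 into its phenoxide, which on warming expels p-toluenesulfinate to give o-quinone methide 30; the ylide carbon (future C2) adds to the methide carbon C3 (C2–C3 bond, ring A rearomatised) to give zwitterion 31, and phenoxide O1 then displaces the sulfide from C2 (C2–O1 bond), a [4+1] annulation in which the one-carbon partner is first nucleophile and then electrophile. The closest known reaction types are the trans-selective [4+1] annulations of o-quinone methides with carbonyl-stabilised sulfonium or ammonium ylides and the asymmetric epoxidations, aziridinations and cyclopropanations with isothiocineole-derived benzylsulfonium ylides; new is a semi-stabilised, aryl-substituted chiral sulfonium ylide as the one-carbon partner of an o-quinone methide. The only ring closed is the dihydrofuran, by a 5-exo-tet substitution at C2. C3 is set in the C–C bond formation, where the bicyclic sulfide leaves one face of the favoured ylide conformer open and an open, anti transition state selects one face of the methide; C2 is set at the ylide carbon in the same event and inverted in the ring closure, which places the two aryl groups trans, also the thermodynamically preferred arrangement. The step needs carbon- rather than oxygen-alkylation of the phenoxide, secured by converting all sulfonium salt into ylide at −78 °C before the quinone methide is released, and a single site of closure, secured by the silyl ether on the C4 oxygen; the remote stereocentres of the lower ring play no part, so control rests on the reagent.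

Step 19
Reactants: 32 bromide of step 18; 33 tert-butyldimethyl(4-vinylphenoxy)silane
Product: 34 gnetumontanin B hepta-TBS bis-TIPS ether, (E)-stilbene
Conditions: Pd[P(t-Bu)3]2 (3 mol%), Cy2NMe (1.5 equiv), dioxane, 80 °C
Reagents that add atoms: none
Why: Heck reaction of the unhindered aryl bromide at the terminal carbon of the styrene, giving the (E)-alkene by syn insertion and syn β-hydride elimination.

Step 20
Reactants: 34 gnetumontanin B hepta-TBS bis-TIPS ether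
Product: 35 gnetumontanin B
Conditions: Bu4NF (12 equiv), AcOH (12 equiv), THF, 0 °C to rt, argon
Reagents that add atoms: none
Why: Fluoride cleaves all nine aryl silyl ethers, and the acetic acid buffer keeps the medium near neutral so that neither acid- nor phenoxide-driven opening of the dihydrofuran rings through quinone methides should disturb C2, C2' or the site of closure of the lower ring.

**Compound list**

1 | 5-bromoresorcinol | Oc1cc(O)cc(Br)c1 | starting material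
2 | 1-bromo-3,5-bis(TBS-oxy)benzene | CC(C)(C)[Si](C)(C)Oc1cc(Br)cc(O[Si](C)(C)C(C)(C)C)c1 | intermediate
3 | 2,4-dihydroxybenzaldehyde | O=Cc1ccc(O)cc1O | starting material
4 | 2,4-bis(TIPS-oxy)benzaldehyde | O=Cc1ccc(O[Si](C(C)C)(C(C)C)C(C)C)cc1O[Si](C(C)C)(C(C)C)C(C)C | intermediate
5 | [2,4-bis(TIPS-oxy)phenyl]methanol | OCc1ccc(O[Si](C(C)C)(C(C)C)C(C)C)cc1O[Si](C(C)C)(C(C)C)C(C)C | intermediate
6 | (1R,4R,5R)-isothiocineole (4,7,7-trimethyl-6-thiabicyclo[3.2.1]octane) | C[C@@H]1CC[C@@H]2C[C@H]1SC2(C)C | starting material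
7 | 2,4-bis(TIPS-oxy)benzyl triflate | O=S(=O)(OCc1ccc(O[Si](C(C)C)(C(C)C)C(C)C)cc1O[Si](C(C)C)(C(C)C)C(C)C)C(F)(F)F | intermediate
8 | S-[2,4-bis(TIPS-oxy)benzyl] sulfonium triflate of 6 (exo on sulfur) | C[C@@H]1CC[C@@H]2C[C@H]1[S@@+](Cc1ccc(O[Si](C(C)C)(C(C)C)C(C)C)cc1O[Si](C(C)C)(C(C)C)C(C)C)C2(C)C.[O-]S(=O)(=O)C(F)(F)F | intermediate
9 | 2,6-dihydroxybenzaldehyde | O=Cc1c(O)cccc1O | starting material
10 | 3-bromo-2,6-dihydroxybenzaldehyde | O=Cc1c(O)ccc(Br)c1O | intermediate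
11 | 3-bromo-2-hydroxy-6-(TBS-oxy)benzaldehyde | O=Cc1c(O[Si](C)(C)C(C)(C)C)ccc(Br)c1O | intermediate
12 | 3,5-bis(TBS-oxy)phenylmagnesium bromide | CC(C)(C)[Si](C)(C)Oc1cc([Mg]Br)cc(O[Si](C)(C)C(C)(C)C)c1 | intermediate
13 | racemic [3-bromo-2-hydroxy-6-(TBS-oxy)phenyl][3,5-bis(TBS-oxy)phenyl]methanol | OC(c1cc(O[Si](C)(C)C(C)(C)C)cc(O[Si](C)(C)C(C)(C)C)c1)c1c(O[Si](C)(C)C(C)(C)C)ccc(Br)c1O | intermediate
14 | racemic 6-bromo-2-{[3,5-bis(TBS-oxy)phenyl](p-tolylsulfonyl)methyl}-3-(TBS-oxy)phenol | Cc1ccc(S(=O)(=O)C(c2cc(O[Si](C)(C)C(C)(C)C)cc(O[Si](C)(C)C(C)(C)C)c2)c2c(O[Si](C)(C)C(C)(C)C)ccc(Br)c2O)cc1 | intermediate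
15 | sulfonium ylide from 8 | C[C@@H]1CC[C@@H]2C[C@H]1[S@@+]([CH-]c1ccc(O[Si](C(C)C)(C(C)C)C(C)C)cc1O[Si](C(C)C)(C(C)C)C(C)C)C2(C)C | intermediate
16 | 2-bromo-5-(TBS-oxy)-6-[3,5-bis(TBS-oxy)benzylidene]cyclohexa-2,4-dien-1-one (alkene geometry not defined) | O=C1C(Br)=CC=C(O[Si](C)(C)C(C)(C)C)C1=Cc1cc(O[Si](C)(C)C(C)(C)C)cc(O[Si](C)(C)C(C)(C)C)c1 | intermediate
17 | (1R,2S)-1-[2,4-bis(TIPS-oxy)phenyl]-2-[3,5-bis(TBS-oxy)phenyl]-2-[3-bromo-2-oxido-6-(TBS-oxy)phenyl]ethyl sulfonium zwitterion of 6 | C[C@@H]1CC[C@@H]2C[C@H]1[S@@+]([C@@H](c1ccc(O[Si](C(C)C)(C(C)C)C(C)C)cc1O[Si](C(C)C)(C(C)C)C(C)C)[C@@H](c1cc(O[Si](C)(C)C(C)(C)C)cc(O[Si](C)(C)C(C)(C)C)c1)c1c(O[Si](C)(C)C(C)(C)C)ccc(Br)c1[O-])C2(C)C | intermediate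
18 | (2S,3S)-7-bromo-4-(TBS-oxy)-3-[3,5-bis(TBS-oxy)phenyl]-2-[2,4-bis(TIPS-oxy)phenyl]-2,3-dihydrobenzofuran | Brc1ccc(O[Si](C)(C)C(C)(C)C)c2c1O[C@H](c1ccc(O[Si](C(C)C)(C(C)C)C(C)C)cc1O[Si](C(C)C)(C(C)C)C(C)C)[C@H]2c1cc(O[Si](C)(C)C(C)(C)C)cc(O[Si](C)(C)C(C)(C)C)c1 | intermediate
19 | 7-lithio analogue of 18 | [Li]c1ccc(O[Si](C)(C)C(C)(C)C)c2c1O[C@H](c1ccc(O[Si](C(C)C)(C(C)C)C(C)C)cc1O[Si](C(C)C)(C(C)C)C(C)C)[C@H]2c1cc(O[Si](C)(C)C(C)(C)C)cc(O[Si](C)(C)C(C)(C)C)c1 | intermediate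
20 | (2S,3S)-dihydrobenzofuran-7-carbaldehyde corresponding to 18 | O=Cc1ccc(O[Si](C)(C)C(C)(C)C)c2c1O[C@H](c1ccc(O[Si](C(C)C)(C(C)C)C(C)C)cc1O[Si](C(C)C)(C(C)C)C(C)C)[C@H]2c1cc(O[Si](C)(C)C(C)(C)C)cc(O[Si](C)(C)C(C)(C)C)c1 | intermediate
21 | (2S,3S)-dihydrobenzofuran-7-ylmethanol corresponding to 18 | OCc1ccc(O[Si](C)(C)C(C)(C)C)c2c1O[C@H](c1ccc(O[Si](C(C)C)(C(C)C)C(C)C)cc1O[Si](C(C)C)(C(C)C)C(C)C)[C@H]2c1cc(O[Si](C)(C)C(C)(C)C)cc(O[Si](C)(C)C(C)(C)C)c1 | intermediate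
22 | (2S,3S)-dihydrobenzofuran-7-ylmethyl triflate from 21 | O=S(=O)(OCc1ccc(O[Si](C)(C)C(C)(C)C)c2c1O[C@H](c1ccc(O[Si](C(C)C)(C(C)C)C(C)C)cc1O[Si](C(C)C)(C(C)C)C(C)C)[C@H]2c1cc(O[Si](C)(C)C(C)(C)C)cc(O[Si](C)(C)C(C)(C)C)c1)C(F)(F)F | intermediate
23 | S-(dihydrobenzofuran-7-ylmethyl) sulfonium triflate from 21 and 6 (exo on sulfur) | C[C@@H]1CC[C@@H]2C[C@H]1[S@@+](Cc1ccc(O[Si](C)(C)C(C)(C)C)c3c1O[C@H](c1ccc(O[Si](C(C)C)(C(C)C)C(C)C)cc1O[Si](C(C)C)(C(C)C)C(C)C)[C@H]3c1cc(O[Si](C)(C)C(C)(C)C)cc(O[Si](C)(C)C(C)(C)C)c1)C2(C)C.[O-]S(=O)(=O)C(F)(F)F | intermediate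
24 | 4-bromo-2,6-dimethoxybenzaldehyde | COc1cc(Br)cc(OC)c1C=O | starting material
25 | 4-bromo-2,6-dihydroxybenzaldehyde | O=Cc1c(O)cc(Br)cc1O | intermediate
26 | 4-bromo-2-hydroxy-6-(TBS-oxy)benzaldehyde | O=Cc1c(O)cc(Br)cc1O[Si](C)(C)C(C)(C)C | intermediate
27 | racemic [4-bromo-2-hydroxy-6-(TBS-oxy)phenyl][3,5-bis(TBS-oxy)phenyl]methanol | OC(c1cc(O[Si](C)(C)C(C)(C)C)cc(O[Si](C)(C)C(C)(C)C)c1)c1c(O)cc(Br)cc1O[Si](C)(C)C(C)(C)C | intermediate
28 | racemic 5-bromo-2-{[3,5-bis(TBS-oxy)phenyl](p-tolylsulfonyl)methyl}-3-(TBS-oxy)phenol | Cc1ccc(S(=O)(=O)C(c2cc(O[Si](C)(C)C(C)(C)C)cc(O[Si](C)(C)C(C)(C)C)c2)c2c(O)cc(Br)cc2O[Si](C)(C)C(C)(C)C)cc1 | intermediate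
29 | sulfonium ylide from 23 | C[C@@H]1CC[C@@H]2C[C@H]1[S@@+]([CH-]c1ccc(O[Si](C)(C)C(C)(C)C)c3c1O[C@H](c1ccc(O[Si](C(C)C)(C(C)C)C(C)C)cc1O[Si](C(C)C)(C(C)C)C(C)C)[C@H]3c1cc(O[Si](C)(C)C(C)(C)C)cc(O[Si](C)(C)C(C)(C)C)c1)C2(C)C | intermediate
30 | 3-bromo-5-(TBS-oxy)-6-[3,5-bis(TBS-oxy)benzylidene]cyclohexa-2,4-dien-1-one (alkene geometry not defined) | O=C1C=C(Br)C=C(O[Si](C)(C)C(C)(C)C)C1=Cc1cc(O[Si](C)(C)C(C)(C)C)cc(O[Si](C)(C)C(C)(C)C)c1 | intermediate
31 | (1R,2S)-1-(lower dihydrobenzofuran-7-yl)-2-[3,5-bis(TBS-oxy)phenyl]-2-[4-bromo-2-oxido-6-(TBS-oxy)phenyl]ethyl sulfonium zwitterion of 6 | C[C@@H]1CC[C@@H]2C[C@H]1[S@@+]([C@@H](c1ccc(O[Si](C)(C)C(C)(C)C)c3c1O[C@H](c1ccc(O[Si](C(C)C)(C(C)C)C(C)C)cc1O[Si](C(C)C)(C(C)C)C(C)C)[C@H]3c1cc(O[Si](C)(C)C(C)(C)C)cc(O[Si](C)(C)C(C)(C)C)c1)[C@@H](c1cc(O[Si](C)(C)C(C)(C)C)cc(O[Si](C)(C)C(C)(C)C)c1)c1c(O[Si](C)(C)C(C)(C)C)cc(Br)cc1[O-])C2(C)C | intermediate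
32 | (2S,3S)-6-bromo-4-(TBS-oxy)-3-[3,5-bis(TBS-oxy)phenyl]-2-[(2S,3S)-lower dihydrobenzofuran-7-yl]-2,3-dihydrobenzofuran | Brc1cc(O[Si](C)(C)C(C)(C)C)c2c(c1)O[C@H](c1ccc(O[Si](C)(C)C(C)(C)C)c3c1O[C@H](c1ccc(O[Si](C(C)C)(C(C)C)C(C)C)cc1O[Si](C(C)C)(C(C)C)C(C)C)[C@H]3c1cc(O[Si](C)(C)C(C)(C)C)cc(O[Si](C)(C)C(C)(C)C)c1)[C@H]2c1cc(O[Si](C)(C)C(C)(C)C)cc(O[Si](C)(C)C(C)(C)C)c1 | intermediate
33 | tert-butyldimethyl(4-vinylphenoxy)silane | C=Cc1ccc(O[Si](C)(C)C(C)(C)C)cc1 | starting material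
34 | gnetumontanin B hepta-TBS bis-TIPS ether | CC(C)(C)[Si](C)(C)Oc1ccc(/C=C/c2cc(O[Si](C)(C)C(C)(C)C)c3c(c2)O[C@H](c2ccc(O[Si](C)(C)C(C)(C)C)c4c2O[C@H](c2ccc(O[Si](C(C)C)(C(C)C)C(C)C)cc2O[Si](C(C)C)(C(C)C)C(C)C)[C@H]4c2cc(O[Si](C)(C)C(C)(C)C)cc(O[Si](C)(C)C(C)(C)C)c2)[C@H]3c2cc(O[Si](C)(C)C(C)(C)C)cc(O[Si](C)(C)C(C)(C)C)c2)cc1 | intermediate
35 | gnetumontanin B | Oc1ccc(/C=C/c2cc(O)c3c(c2)O[C@H](c2ccc(O)c4c2O[C@H](c2ccc(O)cc2O)[C@H]4c2cc(O)cc(O)c2)[C@H]3c2cc(O)cc(O)c2)cc1 | target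

**Step count and risks**

Total step count: 20. Longest linear sequence: 11 steps (steps 5, 6 and 8–13, then 18–20).

Steps most likely to fail:

1. Step 18. The phenoxide of 28 may be O-benzylated by sulfonium salt that has not yet become ylide, the zwitterion may eliminate to a triarylethene instead of closing, the quinone methide may dimerise, or the face selection in the C–C bond formation may be poor. Any cis isomer must be removed by chromatography and not epimerised, because its C3 is the wrong one. The fallback sets out from 27 and 21 and returns at 32, using the known enantioselective C–H insertion of donor/donor rhodium carbenes. Oxidation of 27 (MnO2, CH2Cl2) gives the benzophenone F1. Mitsunobu etherification of its phenol with 21 (PPh3, DIAD, THF) gives the benzyl ether F2. Condensation with hydrazine (N2H4, AcOH cat., EtOH–THF, 70 °C; the crowded carbonyl will be slow) gives the hydrazone F3, which MnO2 oxidises to the diaryldiazomethane F4, used at once. Rh2(S-PTAD)4, dirhodium tetrakis[(S)-(1-adamantyl)(N-phthalimido)acetate] (1 mol%, CH2Cl2, 0 °C; or its enantiomer, whichever a model shows to give 3S), should insert the carbene into the benzylic C–H bond next to the ether oxygen to give the cis-dihydrobenzofuran F5, with C3 set by the catalyst. Brief CF3CO2H in CH2Cl2 at 0 °C then epimerises C2 through the oxygen-stabilised benzylic cation, which only O1 can recapture, to give 32.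

2. Step 10. The same processes as in step 18 may intervene, and in addition the ortho silyl group may shift from oxygen to the ylide carbon. The fallback sets out from 13 and 5 and returns at 18 by the same known carbene sequence. Oxidation of 13 (MnO2) gives the benzophenone F6. Mitsunobu etherification with 5 gives the benzyl ether F7. Hydrazine gives the hydrazone F8, and MnO2 gives the diaryldiazomethane F9. Rh2(S-PTAD)4 then gives the cis-dihydrobenzofuran F10, and CF3CO2H in CH2Cl2 at 0 °C epimerises C2' to give 18.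

3. Step 6. Silylation may take place at the hydroxyl next to bromine, or twice, which would put the ring oxygen of the lower dihydrobenzofuran on the wrong side. The fallback sets out from 9 and returns at 11 with the order of events reversed. The symmetric diol 9 is monosilylated first (TBSCl, 1.0 equiv, imidazole) to give 2-hydroxy-6-(TBS-oxy)benzaldehyde F11, where regiochemistry cannot arise. Amine-mediated ortho-bromination directed by the free phenol (NBS, i-Pr2NH cat., CH2Cl2, 0 °C) then places bromine next to the free hydroxyl and gives 11.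

**Further compounds**

F1 | step 18 | [4-bromo-2-hydroxy-6-(TBS-oxy)phenyl][3,5-bis(TBS-oxy)phenyl]methanone | O=C(c1cc(O[Si](C)(C)C(C)(C)C)cc(O[Si](C)(C)C(C)(C)C)c1)c1c(O)cc(Br)cc1O[Si](C)(C)C(C)(C)C
F2 | step 18 | benzyl ether of F1 with 21 | O=C(c1cc(O[Si](C)(C)C(C)(C)C)cc(O[Si](C)(C)C(C)(C)C)c1)c1c(OCc2ccc(O[Si](C)(C)C(C)(C)C)c3c2O[C@H](c2ccc(O[Si](C(C)C)(C(C)C)C(C)C)cc2O[Si](C(C)C)(C(C)C)C(C)C)[C@H]3c2cc(O[Si](C)(C)C(C)(C)C)cc(O[Si](C)(C)C(C)(C)C)c2)cc(Br)cc1O[Si](C)(C)C(C)(C)C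
F3 | step 18 | hydrazone of F2 (C=N geometry not defined) | NN=C(c1cc(O[Si](C)(C)C(C)(C)C)cc(O[Si](C)(C)C(C)(C)C)c1)c1c(OCc2ccc(O[Si](C)(C)C(C)(C)C)c3c2O[C@H](c2ccc(O[Si](C(C)C)(C(C)C)C(C)C)cc2O[Si](C(C)C)(C(C)C)C(C)C)[C@H]3c2cc(O[Si](C)(C)C(C)(C)C)cc(O[Si](C)(C)C(C)(C)C)c2)cc(Br)cc1O[Si](C)(C)C(C)(C)C
F4 | step 18 | diaryldiazomethane from F3 | [N-]=[N+]=C(c1cc(O[Si](C)(C)C(C)(C)C)cc(O[Si](C)(C)C(C)(C)C)c1)c1c(OCc2ccc(O[Si](C)(C)C(C)(C)C)c3c2O[C@H](c2ccc(O[Si](C(C)C)(C(C)C)C(C)C)cc2O[Si](C(C)C)(C(C)C)C(C)C)[C@H]3c2cc(O[Si](C)(C)C(C)(C)C)cc(O[Si](C)(C)C(C)(C)C)c2)cc(Br)cc1O[Si](C)(C)C(C)(C)C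
F5 | step 18 | (2R,3S)-cis isomer of 32 at the upper ring | Brc1cc(O[Si](C)(C)C(C)(C)C)c2c(c1)O[C@@H](c1ccc(O[Si](C)(C)C(C)(C)C)c3c1O[C@H](c1ccc(O[Si](C(C)C)(C(C)C)C(C)C)cc1O[Si](C(C)C)(C(C)C)C(C)C)[C@H]3c1cc(O[Si](C)(C)C(C)(C)C)cc(O[Si](C)(C)C(C)(C)C)c1)[C@H]2c1cc(O[Si](C)(C)C(C)(C)C)cc(O[Si](C)(C)C(C)(C)C)c1
F6 | step 10 | [3-bromo-2-hydroxy-6-(TBS-oxy)phenyl][3,5-bis(TBS-oxy)phenyl]methanone | O=C(c1cc(O[Si](C)(C)C(C)(C)C)cc(O[Si](C)(C)C(C)(C)C)c1)c1c(O[Si](C)(C)C(C)(C)C)ccc(Br)c1O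
F7 | step 10 | 2,4-bis(TIPS-oxy)benzyl ether of F6 | O=C(c1cc(O[Si](C)(C)C(C)(C)C)cc(O[Si](C)(C)C(C)(C)C)c1)c1c(O[Si](C)(C)C(C)(C)C)ccc(Br)c1OCc1ccc(O[Si](C(C)C)(C(C)C)C(C)C)cc1O[Si](C(C)C)(C(C)C)C(C)C
F8 | step 10 | hydrazone of F7 (C=N geometry not defined) | NN=C(c1cc(O[Si](C)(C)C(C)(C)C)cc(O[Si](C)(C)C(C)(C)C)c1)c1c(O[Si](C)(C)C(C)(C)C)ccc(Br)c1OCc1ccc(O[Si](C(C)C)(C(C)C)C(C)C)cc1O[Si](C(C)C)(C(C)C)C(C)C
F9 | step 10 | diaryldiazomethane from F8 | [N-]=[N+]=C(c1cc(O[Si](C)(C)C(C)(C)C)cc(O[Si](C)(C)C(C)(C)C)c1)c1c(O[Si](C)(C)C(C)(C)C)ccc(Br)c1OCc1ccc(O[Si](C(C)C)(C(C)C)C(C)C)cc1O[Si](C(C)C)(C(C)C)C(C)C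
F10 | step 10 | (2R,3S)-cis isomer of 18 | Brc1ccc(O[Si](C)(C)C(C)(C)C)c2c1O[C@@H](c1ccc(O[Si](C(C)C)(C(C)C)C(C)C)cc1O[Si](C(C)C)(C(C)C)C(C)C)[C@H]2c1cc(O[Si](C)(C)C(C)(C)C)cc(O[Si](C)(C)C(C)(C)C)c1
F11 | step 6 | 2-hydroxy-6-(TBS-oxy)benzaldehyde | O=Cc1c(O)cccc1O[Si](C)(C)C(C)(C)C
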